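Count the activator first.

| flask | starting material | activator | capture agent | remark | time |
|---|---|---|---|---|---|
| Saturday's | 0.17 M | 0.80 equiv | 0.051 M | run made earlier |  |
| Thursday's | 0.17 M | 0.40 equiv | 0.051 M | run made earlier |  |
| Sunday's | 0.17 M | 1.6 equiv | 0.051 M | run made earlier |  |
| Monday's | 0.17 M | 0.80 equiv | 0.025 M | run made earlier |  |
| beta | 0.17 M | 0.800 equiv (fed, over 1.0 h) | 0.0510 M | all else is in the flask from the start; the feed brings no volume worth counting | 2.5 h |
| delta | 0.17 M | 0.800 equiv | 0.0510 M | everything together at the start | 2.5 h |
| gamma | 0.17 M (fed, over 1.0 h) | 0.800 equiv | 0.0510 M | all else is in the flask from the start; the feed brings no volume worth counting | 2.5 h |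

- Saturday's (time / min: ring / %): 8.00: 0.9; 12.0: 3.3; 20.0: 5.8; 30.0: 10.5; 50.0: 19.9; 90.0: 37.2
- Thursday's (time / min: ring / %): 8.00: 0.1; 12.0: 1.5; 20.0: 2.4; 30.0: 5.6; 50.0: 11.6; 90.0: 20.4
- Sunday's (time / min: ring / %): 6.00: 0.9; 20.0: 9.6; 30.0: 18.0; 50.0: 33.1; 60.0: 39.4; 90.0: 57.2
- Monday's (time / min: ring / %): 20.0: 5.0; 40.0: 14.8; 50.0: 19.6; 80.0: 34.1; 90.0: 37.7

(standard deviation of a reading: 0.5 percentage points)

* which flask leads in amount of ring, in percent of the starting material charged ("all alike" within 1.5 percentage points) (beta / delta / gamma / all alike)
* how much ring is there at the end, in percent of the starting material charged: beta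
* how much ring is there at the end, in percent of the starting material charged: delta
* how much ring is there at the end, in percent of the starting material charged: gamma

- what was read earlier has a scatter of 0.5 percentage points, one standard deviation

The bench rule of thumb is first-order loss of starting material with a steady constant, the activator acting as a catalyst and the starting material lost appearing as ring. I read that constant from Saturday's run, between its readings at 30.0 min and 90.0 min, as 0.00590 min⁻¹, and the line starts after a lag of 11.2 min. For delta the rule then gives 55.9%.

But in delta, with 0.800 equiv charged, activator is the limiting reagent against starting material. If each ring costs one activator, which I assume and the readings do not prove, ring can rise no higher than the activator ceiling, the equivalents charged read as percent of the starting material, 80.0%. Saturday's last reading stands at 46.5% of its ceiling and Thursday's at 51.0% of its own, while the rule asks delta for 69.9%, so delta lies further up than either reading.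

I therefore let the gap to the ceiling close exponentially. The same two readings give 0.00808 min⁻¹, with a lag of 12.6 min. My delta is 53.6%. Taking 30.0 min off for a feed, my beta and gamma are 46.4%.

The forecast names delta as leader, with 55.8% (52.5% to 59%), beta 47.3% and gamma 47%, holding that the activator “behaves as if it is not consumed”. My delta lies lower than its figure, inside its range.

Delta gives 54.2%, beta 46.5% and gamma 46.9%, so delta leads.

    starting material + activator → activated form (k = 11.7 M⁻¹ h⁻¹)
    starting material + activated form → open dimer (k = 0.301 M⁻¹ h⁻¹)
    activated form → ring (k = 0.949 h⁻¹)
    capture agent + activated form → trapped intermediate (k = 1.13 M⁻¹ h⁻¹)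

In beta at 2.50 h, activated form goes to ring 18 times as fast as to trapped intermediate, and starting material goes to activated form 27 times as fast as to open dimer. Beta holds 74.2% ring at 25.0 h, 92.8% of the ceiling. The neighbour of beta with [starting material] at 0.10 M has the same ceiling and holds 39.0% ring at 2.50 h, 48.8% of it.

The earlier runs and the new flask are simulated for an exercise; scatter was added.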